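The cyclopentane ring (indane numbering: C1, C2, C3, C3a, C7a) is closed last, by forming C1–C2 in an intramolecular nitrile oxide–alkene cycloaddition. The step exploits the 1,3-dioxygenated array O–C2–C1–Cα–O (Cα = acetoxy carbon): a nitrile oxide at C2, tethered through C3 to C3a, adds across a (Z)-enoate on C7a, making C1–C2 and Cα–O together, setting C1 and Cα, and leaving an isoxazoline whose N–O bond, absent from the target, is cleaved later to the masked aldol. The precursor is a fully substituted bromocyclohexane; the isoxazoline ester then takes up a chiral 1,5-bis-Grignard reagent that builds the second ring at C1'.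

Key step: step 15

Remark on the chemistry: 1 and 19 are taken as commercial; C1'–C6' label the second ring (C3' = CMe2, C4' = CHBr); C2 of ketones 8–10 is epimerisable and is drawn in the configuration to which step 9 equilibrates it.

Step 1
Reactants: 1 1,4-dioxaspiro[4.5]dec-6-en-8-one
Product: 2 (R)-1,4-dioxaspiro[4.5]dec-6-en-8-ol
Conditions: (S)-Me-CBS oxazaborolidine (cat.), BH3·SMe2, THF, −20 °C; MeOH
Reagents that add atoms: none
Why: Corey–Bakshi–Shibata 1,2-reduction of the enone, with the vinyl branch acting as the large group, should deliver hydride to one face and give the (R)-allylic alcohol.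

Step 2
Reactants: 2 (R)-allylic alcohol
Product: 3 (R)-TBS ether of 2
Conditions: TBSCl, imidazole, DMF, rt
Reagents that add atoms: tert-butyldimethylsilyl chloride, CC(C)(C)[Si](C)(C)Cl
Why: Standard silylation of a secondary alcohol installs the bulky group that later steers both cuprate additions.

Step 3
Reactants: 3 TBS ether ketal
Product: 4 (R)-4-[(tert-butyldimethylsilyl)oxy]cyclohex-2-en-1-one
Conditions: PPTS, acetone/H2O, 55 °C
Reagents that add atoms: water, O
Why: Mild acid-catalysed ketal hydrolysis unmasks the enone while the silyl ether should survive.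

Step 4
Reactants: 4 silyloxy enone
Product: 5 (3R,4R)-3-allyl-4-(TBS-oxy)-1-(trimethylsilyloxy)cyclohex-1-ene
Conditions: allylMgBr, CuBr·SMe2 (cat.), LiCl, TMSCl, THF, −78 °C; Et3N
Reagents that add atoms: allylmagnesium bromide, C=CC[Mg]Br; chlorotrimethylsilane, C[Si](C)(C)Cl
Why: Copper-catalysed, TMSCl-accelerated conjugate addition should occur anti to the 4-silyloxy group and trap the enolate regiospecifically as its silyl enol ether.

Step 5
Reactants: 5 silyl enol ether
Product: 6 (R)-3-allyl-4-[(tert-butyldimethylsilyl)oxy]cyclohex-2-en-1-one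
Conditions: IBX·MPO (4-methoxypyridine N-oxide), DMSO, rt
Reagents that add atoms: none
Why: Saegusa-type dehydrogenation of the regiodefined silyl enol ether restores the enone with allyl on the β-carbon, deliberately erasing the centre made in step 4.

Step 6
Reactants: 6 3-allyl enone
Product: 7 (3S,4R)-3-allyl-3-methyl-4-(TBS-oxy)-1-(trimethylsilyloxy)cyclohex-1-ene
Conditions: Me2CuLi, TMSCl, THF, −78 → −40 °C; Et3N
Reagents that add atoms: lithium dimethylcuprate, [Li+].C[Cu-]C; chlorotrimethylsilane, C[Si](C)(C)Cl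
Why: Gilman conjugate addition again takes place anti to the γ-silyloxy group, so methyl enters trans to OTBS and the quaternary carbon (C3a) is set with allyl cis to OTBS.

Step 7
Reactants: 7 silyl enol ether
Product: 8 (2R,3S,4R)-3-allyl-4-(TBS-oxy)-2-(dimethoxymethyl)-3-methylcyclohexan-1-one
Conditions: HC(OMe)3, BF3·OEt2, CH2Cl2, −78 °C
Reagents that add atoms: trimethyl orthoformate, COC(OC)OC
Why: Mukaiyama-type alkylation of the silyl enol ether by the dimethoxycarbenium ion installs the one-carbon acetal (future C1) at the hindered α-carbon, whose configuration need not be controlled here because step 9 equilibrates it.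

Step 8
Reactants: 8 β-keto acetal silyl ether
Product: 9 (2R,3S,4R)-3-allyl-2-(dimethoxymethyl)-4-hydroxy-3-methylcyclohexan-1-one
Conditions: Bu4NF, THF, 0 °C
Reagents that add atoms: none
Why: Fluoride cleavage of the silyl ether frees the secondary alcohol, which is cis to allyl and trans to methyl.

Step 9
Reactants: 9 hydroxy ketone
Product: 10 (2R,3S,4S)-3-allyl-4-bromo-2-(dimethoxymethyl)-3-methylcyclohexan-1-one
Conditions: CBr4, P(n-C8H17)3, toluene, 70 °C; then K2CO3, MeOH, rt
Reagents that add atoms: carbon tetrabromide, BrC(Br)(Br)Br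
Why: Appel bromination proceeds by SN2 inversion of the oxyphosphonium salt to give bromide cis to the quaternary methyl, and base then equilibrates C2 so that the acetal sits equatorial (trans to allyl) in the chair with equatorial bromide and axial methyl.

Step 10
Reactants: 10 bromo ketone
Product: 11 (1R,2S,3S,4S)-3-allyl-4-bromo-2-(dimethoxymethyl)-1,3-dimethylcyclohexan-1-ol
Conditions: MeMgBr, CeCl3, THF, −78 °C
Reagents that add atoms: methylmagnesium bromide, C[Mg]Br
Why: Organocerium 1,2-addition to the enolisable ketone takes the equatorial trajectory, anti to the axial 3-methyl group, and should give the axial tertiary alcohol cis to that methyl.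

Step 11
Reactants: 11 hydroxy acetal
Product: 12 (1S,2S,3S,6R)-2-allyl-3-bromo-2,6-dimethyl-6-[(triethylsilyl)oxy]cyclohexane-1-carbaldehyde
Conditions: Et3SiOTf, 2,4,6-collidine, CH2Cl2, 0 °C; then H2O
Reagents that add atoms: triethylsilyl trifluoromethanesulfonate, CC[Si](CC)(CC)OS(=O)(=O)C(F)(F)F; water, O
Why: The silyl triflate–collidine pair silylates the tertiary alcohol and converts the dimethyl acetal through a collidinium adduct into the aldehyde on aqueous work-up, avoiding protic acid that could cause retro-aldol or dehydration.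

Step 12
Reactants: 12 aldehyde
Product: 13 methyl (Z)-3-[(1S,2S,3S,6R)-2-allyl-3-bromo-2,6-dimethyl-6-(triethylsilyloxy)cyclohexyl]acrylate
Conditions: (CF3CH2O)2P(O)CH2CO2Me, KN(SiMe3)2, 18-crown-6, THF, −78 °C
Reagents that add atoms: methyl bis(2,2,2-trifluoroethyl)phosphonoacetate, COC(=O)CP(=O)(OCC(F)(F)F)OCC(F)(F)F
Why: Still–Gennari olefination should give the (Z)-enoate under kinetic control, and the silyl ether blocks lactonisation of the tertiary oxygen onto the cis ester.

Step 13
Reactants: 13 (Z)-enoate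
Product: 14 methyl (Z)-3-[(1S,2S,3S,6R)-3-bromo-2,6-dimethyl-2-(2-oxoethyl)-6-(triethylsilyloxy)cyclohexyl]acrylate
Conditions: OsO4 (cat.), NaIO4, 2,6-lutidine, dioxane/H2O, rt
Reagents that add atoms: osmium tetroxide, O=[Os](=O)(=O)=O; sodium periodate, [Na+].[O-]I(=O)(=O)=O
Why: Lemieux–Johnson cleavage should select the electron-rich terminal alkene over the hindered, electron-poor enoate and turns allyl into the C3–C2 aldehyde arm.

Step 14
Reactants: 14 aldehyde
Product: 15 aldoxime of 14
Conditions: NH2OH·HCl, pyridine, EtOH, 0 °C → rt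
Reagents that add atoms: hydroxylamine hydrochloride, NO.Cl
Why: Condensation of the unhindered aldehyde with hydroxylamine gives the aldoxime, whose E/Z ratio is irrelevant.

Step 15
Reactants: 15 aldoxime
Product: 18 isoxazoline ester, via hydroximoyl chloride 16 (not isolated), via nitrile oxide 17 (not isolated)
Conditions: NCS, pyridine (cat.), CHCl3, 40 °C; then Et3N (slow addition), CH2Cl2 (high dilution), 0 °C → rt
Reagents that add atoms: none
Why: Chlorination of the oxime and dehydrochlorination of 16 give nitrile oxide 17, which adds in a concerted, suprafacial 1,3-dipolar cycloaddition to the tethered (Z)-enoate; the closest known reaction type is the intramolecular nitrile oxide–olefin cycloaddition to cyclopenta-fused isoxazolines. The carbocycle (C1, C2, C3, C3a, C7a) closes in the 5-exo sense by C2→C1 bonding across a three-atom tether, trans-fused because both arms are equatorial on the chair, and the isoxazoline (O–N=C2–C1–Cα) closes in the same act by O→Cα bonding. C1 is controlled by A(1,3) strain: the cis ester forces H-7a into the alkene plane, so only the face turned toward C3a is reachable and H-1 should end trans to H-7a with the Cα branch anti to C7. Cα is fixed relative to C1 by stereospecific syn addition to the Z-alkene (H-1 and H-α cis). The step needs cyclisation to outrun furoxan dimerisation, which the tether and slow base addition at high dilution should secure, and a single regiochemistry, which the tether enforces because the other mode would give a bridged ring.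

Step 16
Reactants: 19 (S)-pantolactone
Product: 20 (S)-O-triisopropylsilyl pantolactone
Conditions: i-Pr3SiOTf, 2,6-lutidine, CH2Cl2, 0 °C → rt
Reagents that add atoms: triisopropylsilyl trifluoromethanesulfonate, CC(C)[Si](C(C)C)(C(C)C)OS(=O)(=O)C(F)(F)F
Why: Silyl triflate silylation of the hindered α-hydroxy lactone, with TIPS chosen because it resists 1,3-migration to the alkoxide formed in step 18.

Step 17
Reactants: 20 silyl lactone
Product: 21 (3S)-lactol
Conditions: i-Bu2AlH, CH2Cl2, −78 °C
Reagents that add atoms: none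
Why: Low-temperature hydride reduction of the lactone stops at the stable aluminium hemiacetal and gives the lactol on work-up.

Step 18
Reactants: 21 lactol
Product: 22 (R)-2,2-dimethyl-3-[(triisopropylsilyl)oxy]pent-4-en-1-ol
Conditions: Ph3PCH3Br, KOt-Bu, THF, 0 °C → rt
Reagents that add atoms: methyltriphenylphosphonium bromide, C[P+](c1ccccc1)(c1ccccc1)c1ccccc1.[Br-]
Why: Wittig methylenation of the lactol through its open hydroxy aldehyde adds the fifth chain carbon without touching the stereocentre.

Step 19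
Reactants: 22 alkenol
Product: 23 (R)-2,2-dimethyl-3-[(triisopropylsilyl)oxy]pentane-1,5-diol
Conditions: 9-BBN, THF, rt; then NaOH, H2O2
Reagents that add atoms: hydrogen peroxide, OO
Why: Anti-Markovnikov hydroboration–oxidation of the terminal alkene gives the primary alcohol.

Step 20
Reactants: 23 diol
Product: 24 (R)-1,5-dibromo-2,2-dimethyl-3-[(triisopropylsilyl)oxy]pentane
Conditions: CBr4, PPh3, CH2Cl2, 0 → 40 °C
Reagents that add atoms: carbon tetrabromide, BrC(Br)(Br)Br
Why: Double Appel reaction converts both primary alcohols (one neopentylic, hence the warming) into bromides and leaves the silyloxy stereocentre untouched.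

Step 21
Reactants: 18 isoxazoline ester; 24 dibromide
Product: 27 annulated silyloxy cyclohexanol, via bis-Grignard reagent 25 (not isolated), via keto Grignard intermediate 26 (not isolated)
Conditions: 24, Mg, THF, 45 °C; then MgBr2·OEt2, 18 in CH2Cl2, −78 → 0 °C; aq. NH4Cl
Reagents that add atoms: none
Why: Bis-Grignard annulation of an ester to a cyclohexanol, in which the unhindered primary terminus should acylate first and the neopentyl terminus then closes the six-membered ring onto ketone 26 held in a magnesium chelate with the isoxazoline heteroatoms, attacking from the H-α side anti to C1 (Cram chelate model) and so setting C1'.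

Step 22
Reactants: 27 bis-silyl ether
Product: 28 isoxazoline triol
Conditions: Bu4NF, AcOH, THF, 50 °C
Reagents that add atoms: none
Why: Buffered fluoride removes both silyl ethers and exposes the C4' alcohol, which is axial and trans to the C1' hydroxyl in the chair anchored by the equatorial side chain.

Step 23
Reactants: 28 triol
Product: 29 dibromo isoxazoline diol
Conditions: CBr4, P(n-C8H17)3, 2,6-di-tert-butylpyridine, toluene, 70 °C
Reagents that add atoms: carbon tetrabromide, BrC(Br)(Br)Br
Why: Appel bromination of the only secondary alcohol proceeds by SN2 inversion of the axial oxyphosphonium salt and should give the equatorial bromide cis to the C1' hydroxyl, the tertiary alcohols being too hindered to be activated.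

Step 24
Reactants: 29 isoxazoline
Product: 30 β-hydroxy ketone
Conditions: Mo(CO)6, MeCN/H2O, 80 °C
Reagents that add atoms: water, O
Why: Reductive N–O cleavage by Mo(CO)6 and hydrolysis of the resulting β-hydroxy imine unmask the aldol without reducing the alkyl bromides.

Step 25
Reactants: 30 β-hydroxy ketone
Product: 31 β-acetoxy ketone
Conditions: Ac2O, pyridine, DMAP (cat.), CH2Cl2, 0 °C → rt
Reagents that add atoms: acetic anhydride, CC(=O)OC(C)=O
Why: DMAP-catalysed acylation should take the only secondary alcohol (Cα–OH) and leave both tertiary alcohols, the C2 oxygen being still protected as the ketone.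

Step 26
Reactants: 31 β-acetoxy ketone
Product: 32 CNP0166243.1
Conditions: LiBH(s-Bu)3, THF, −78 °C; AcOH
Reagents that add atoms: none
Why: The bulky hydride should attack the cyclopentanone from the face opposite the adjacent C1 side chain, giving the C2 alcohol cis to that chain (1,3-syn to the acetate), and the cold acidic quench suppresses acetyl migration.

Compound list
1 | 1,4-dioxaspiro[4.5]dec-6-en-8-one | O=C1C=CC2(CC1)OCCO2 | starting material
2 | (R)-1,4-dioxaspiro[4.5]dec-6-en-8-ol | O[C@H]1C=CC2(CC1)OCCO2 | intermediate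
3 | (R)-tert-butyl(1,4-dioxaspiro[4.5]dec-6-en-8-yloxy)dimethylsilane | CC(C)(C)[Si](C)(C)O[C@H]1C=CC2(CC1)OCCO2 | intermediate
4 | (R)-4-[(tert-butyldimethylsilyl)oxy]cyclohex-2-en-1-one | CC(C)(C)[Si](C)(C)O[C@H]1C=CC(=O)CC1 | intermediate
5 | (3R,4R)-3-allyl-4-[(tert-butyldimethylsilyl)oxy]-1-[(trimethylsilyl)oxy]cyclohex-1-ene (allyl trans to OTBS) | C=CC[C@@H]1C=C(O[Si](C)(C)C)CC[C@H]1O[Si](C)(C)C(C)(C)C | intermediate
6 | (R)-3-allyl-4-[(tert-butyldimethylsilyl)oxy]cyclohex-2-en-1-one | C=CCC1=CC(=O)CC[C@H]1O[Si](C)(C)C(C)(C)C | intermediate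
7 | (3S,4R)-3-allyl-4-[(tert-butyldimethylsilyl)oxy]-3-methyl-1-[(trimethylsilyl)oxy]cyclohex-1-ene (methyl trans, allyl cis to OTBS) | C=CC[C@]1(C)[C@H](O[Si](C)(C)C(C)(C)C)CCC(O[Si](C)(C)C)=C1 | intermediate
8 | (2R,3S,4R)-3-allyl-4-[(tert-butyldimethylsilyl)oxy]-2-(dimethoxymethyl)-3-methylcyclohexan-1-one | C=CC[C@]1(C)[C@H](O[Si](C)(C)C(C)(C)C)CCC(=O)[C@H]1C(OC)OC | intermediate
9 | (2R,3S,4R)-3-allyl-2-(dimethoxymethyl)-4-hydroxy-3-methylcyclohexan-1-one | C=CC[C@]1(C)[C@H](O)CCC(=O)[C@H]1C(OC)OC | intermediate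
10 | (2R,3S,4S)-3-allyl-4-bromo-2-(dimethoxymethyl)-3-methylcyclohexan-1-one (Br cis to methyl) | C=CC[C@]1(C)[C@@H](Br)CCC(=O)[C@H]1C(OC)OC | intermediate
11 | (1R,2S,3S,4S)-3-allyl-4-bromo-2-(dimethoxymethyl)-1,3-dimethylcyclohexan-1-ol | C=CC[C@]1(C)[C@@H](Br)CC[C@@](C)(O)[C@H]1C(OC)OC | intermediate
12 | (1S,2S,3S,6R)-2-allyl-3-bromo-2,6-dimethyl-6-[(triethylsilyl)oxy]cyclohexane-1-carbaldehyde | C=CC[C@]1(C)[C@@H](Br)CC[C@@](C)(O[Si](CC)(CC)CC)[C@H]1C=O | intermediate
13 | methyl (Z)-3-[(1S,2S,3S,6R)-2-allyl-3-bromo-2,6-dimethyl-6-[(triethylsilyl)oxy]cyclohexyl]acrylate | C=CC[C@]1(C)[C@@H](Br)CC[C@@](C)(O[Si](CC)(CC)CC)[C@H]1/C=C\C(=O)OC | intermediate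
14 | methyl (Z)-3-[(1S,2S,3S,6R)-3-bromo-2,6-dimethyl-2-(2-oxoethyl)-6-[(triethylsilyl)oxy]cyclohexyl]acrylate | O=CC[C@]1(C)[C@@H](Br)CC[C@@](C)(O[Si](CC)(CC)CC)[C@H]1/C=C\C(=O)OC | intermediate
15 | methyl (Z)-3-[(1S,2S,3S,6R)-3-bromo-2-[2-(hydroxyimino)ethyl]-2,6-dimethyl-6-[(triethylsilyl)oxy]cyclohexyl]acrylate (oxime E/Z mixture) | ON=CC[C@]1(C)[C@@H](Br)CC[C@@](C)(O[Si](CC)(CC)CC)[C@H]1/C=C\C(=O)OC | intermediate
16 | hydroximoyl chloride of 15 | ON=C(Cl)C[C@]1(C)[C@@H](Br)CC[C@@](C)(O[Si](CC)(CC)CC)[C@H]1/C=C\C(=O)OC | intermediate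
17 | nitrile oxide from 16 | [O-][N+]#CC[C@]1(C)[C@@H](Br)CC[C@@](C)(O[Si](CC)(CC)CC)[C@H]1/C=C\C(=O)OC | intermediate
18 | isoxazoline ester: methyl 4,5-dihydroisoxazole-5-carboxylate fused across C1–C2 of the 4-bromo-3a,7-dimethyl-7-(triethylsilyloxy)hexahydroindane; H-1 and H-α cis, H-1 trans to H-7a, other centres as in the target | O1N=C2C[C@]3(C)[C@@H](Br)CC[C@@](C)(O[Si](CC)(CC)CC)[C@H]3[C@@H]2[C@@H]1C(=O)OC | intermediate
19 | (S)-pantolactone, (3S)-3-hydroxy-4,4-dimethyldihydrofuran-2(3H)-one | CC1(C)COC(=O)[C@H]1O | starting material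
20 | (S)-4,4-dimethyl-3-[(triisopropylsilyl)oxy]dihydrofuran-2(3H)-one | CC1(C)COC(=O)[C@H]1O[Si](C(C)C)(C(C)C)C(C)C | intermediate
21 | (3S)-4,4-dimethyl-3-[(triisopropylsilyl)oxy]tetrahydrofuran-2-ol (anomer mixture) | CC1(C)COC(O)[C@H]1O[Si](C(C)C)(C(C)C)C(C)C | intermediate
22 | (R)-2,2-dimethyl-3-[(triisopropylsilyl)oxy]pent-4-en-1-ol | C=C[C@@H](O[Si](C(C)C)(C(C)C)C(C)C)C(C)(C)CO | intermediate
23 | (R)-2,2-dimethyl-3-[(triisopropylsilyl)oxy]pentane-1,5-diol | OCC[C@@H](O[Si](C(C)C)(C(C)C)C(C)C)C(C)(C)CO | intermediate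
24 | (R)-1,5-dibromo-2,2-dimethyl-3-[(triisopropylsilyl)oxy]pentane | BrCC[C@@H](O[Si](C(C)C)(C(C)C)C(C)C)C(C)(C)CBr | intermediate
25 | 1,5-bis(bromomagnesio) reagent from 24 | Br[Mg]CC[C@@H](O[Si](C(C)C)(C(C)C)C(C)C)C(C)(C)C[Mg]Br | intermediate
26 | isoxazolinyl ketone carrying the neopentyl Grignard terminus | O1N=C2C[C@]3(C)[C@@H](Br)CC[C@@](C)(O[Si](CC)(CC)CC)[C@H]3[C@@H]2[C@@H]1C(=O)CC[C@@H](O[Si](C(C)C)(C(C)C)C(C)C)C(C)(C)C[Mg]Br | intermediate
27 | isoxazoline with the annulated ring: C1' tertiary alcohol (target configuration), C4' silyl ether trans to the C1' hydroxyl, C7 triethylsilyl ether | O1N=C2C[C@]3(C)[C@@H](Br)CC[C@@](C)(O[Si](CC)(CC)CC)[C@H]3[C@@H]2[C@@H]1[C@@]4(O)CC[C@@H](O[Si](C(C)C)(C(C)C)C(C)C)C(C)(C)C4 | intermediate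
28 | isoxazoline triol (C7–OH, C1'–OH, C4'–OH, the last trans to C1'–OH) | O1N=C2C[C@]3(C)[C@@H](Br)CC[C@@](C)(O)[C@H]3[C@@H]2[C@@H]1[C@@]4(O)CC[C@@H](O)C(C)(C)C4 | intermediate
29 | dibromo isoxazoline diol (C4'–Br cis to C1'–OH) | O1N=C2C[C@]3(C)[C@@H](Br)CC[C@@](C)(O)[C@H]3[C@@H]2[C@@H]1[C@@]4(O)CC[C@H](Br)C(C)(C)C4 | intermediate
30 | (1R,3aS,4S,7R,7aS)-4-bromo-1-{(R)-[(1R,4S)-4-bromo-1-hydroxy-3,3-dimethylcyclohexyl](hydroxy)methyl}-7-hydroxy-3a,7-dimethyloctahydro-2H-inden-2-one | O[C@H]([C@@H]1C(=O)C[C@]2(C)[C@@H](Br)CC[C@@](C)(O)[C@@H]12)[C@@]1(O)CC[C@H](Br)C(C)(C)C1 | intermediate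
31 | (R)-[(1R,4S)-4-bromo-1-hydroxy-3,3-dimethylcyclohexyl][(1R,3aS,4S,7R,7aS)-4-bromo-7-hydroxy-3a,7-dimethyl-2-oxooctahydro-1H-inden-1-yl]methyl acetate | CC(=O)O[C@H]([C@@H]1C(=O)C[C@]2(C)[C@@H](Br)CC[C@@](C)(O)[C@@H]12)[C@@]1(O)CC[C@H](Br)C(C)(C)C1 | intermediate
32 | CNP0166243.1, (R)-[(1R,4S)-4-bromo-1-hydroxy-3,3-dimethylcyclohexyl][(1S,2R,3aS,4S,7R,7aS)-4-bromo-2,7-dihydroxy-3a,7-dimethyloctahydro-1H-inden-1-yl]methyl acetate | CC(=O)O[C@H]([C@@H]1[C@H](O)C[C@]2(C)[C@@H](Br)CC[C@@](C)(O)[C@@H]12)[C@@]1(O)CC[C@H](Br)C(C)(C)C1 | target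

Total steps: 26. Longest linear sequence: 21 steps (steps 1–15 and 21–26); steps 16–20 make the bis-electrophile 24 in a separate branch.

Steps most likely to fail

Step 21 (bis-Grignard annulation). The one-pot double addition may oligomerise, the neopentyl terminus may attack first, or the ring closure may follow an open Felkin–Anh mode instead of the chelate, which would invert C1'.

Step 23 (late Appel bromination at C4'). The axial oxyphosphonium ion may undergo anti elimination toward C5' or methyl migration from C3' instead of substitution, and the free tertiary alcohols may be activated on heating. The fallback sets out from 28 and comes back at 29. The secondary alcohol is sulfonylated selectively (ClCH2SO2Cl, pyridine, 0 °C) to the chloromethanesulfonate F1, a compact, isolable leaving group that does not require heating with a phosphine, and is displaced with LiBr (DMF, 40 °C) with inversion to 29.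

Step 26 (hydride reduction of the β-acetoxy ketone). Facial selectivity may be poor because the angular C3a methyl shields the face that the hydride must use, and the acetate may migrate or be eliminated. The fallback sets out from 30 and comes back at 32. Hydroxyl-directed syn reduction (Et2BOMe, NaBH4, THF/MeOH, −78 °C) through the boron chelate gives the 1,3-syn diol F2. The less hindered C2 hydroxyl is silylated (Et3SiCl, imidazole, CH2Cl2, −20 °C) to F3, the Cα hydroxyl is acetylated (Ac2O, DMAP, pyridine) to F4, and HF·pyridine removes the silyl group to give 32.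

Further compounds
F1 | step 23 | C4' chloromethanesulfonate of 28 | O1N=C2C[C@]3(C)[C@@H](Br)CC[C@@](C)(O)[C@H]3[C@@H]2[C@@H]1[C@@]4(O)CC[C@@H](OS(=O)(=O)CCl)C(C)(C)C4
F2 | step 26 | deacetyl target (C2,Cα syn diol) | O[C@H]([C@@H]1[C@H](O)C[C@]2(C)[C@@H](Br)CC[C@@](C)(O)[C@@H]12)[C@@]1(O)CC[C@H](Br)C(C)(C)C1
F3 | step 26 | C2 triethylsilyl ether of F2 | O[C@H]([C@@H]1[C@H](O[Si](CC)(CC)CC)C[C@]2(C)[C@@H](Br)CC[C@@](C)(O)[C@@H]12)[C@@]1(O)CC[C@H](Br)C(C)(C)C1
F4 | step 26 | C2 triethylsilyl ether of the target | CC(=O)O[C@H]([C@@H]1[C@H](O[Si](CC)(CC)CC)C[C@]2(C)[C@@H](Br)CC[C@@](C)(O)[C@@H]12)[C@@]1(O)CC[C@H](Br)C(C)(C)C1
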